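The data were generated by integration on assumed constants; the scatter is artificial.

One move has to be chosen for flask delta at 25 h, so the first job is to read what its stall means.

| setting | delta | eta | flask |
|---|---|---|---|
| G | 1 M | 1 M | 1.0 M |
| X | 14 mol% | 28 mol% | 14 mol% |
| temperature | 25 °C | 10 °C | 25 °C |
| remark | the very flask that is asked about, followed so far | run made earlier |  |
| time |  |  | 25 h |

| run | time / h | Q / % |
|---|---|---|
| delta | 3.00 | 18.8 |
| delta | 8.00 | 28.7 |
| delta | 15.0 | 31.9 |
| delta | 25.0 | 34.0 |
| eta | 2.00 | 9.2 |
| eta | 4.00 | 17.9 |
| eta | 5.00 | 21.2 |
| eta | 8.00 | 30.2 |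

(each reading ± 0.5 percentage points)

- ochre: change nothing and wait 2.0 d more
- violet: at 25 h take out 90% of the Q then present, then wait 2.0 d
- blue: at 25 h raise the temperature by 10 K, then wait 2.0 d
- grey: at 25 h add X, 50.0% of the amount charged, then wait 2.0 d

- Q, in percent of the G first charged, at 25 h
- which option adds most Q ("none" when 2 percentage points or less is all one gets) (ochre / violet / blue / grey / none)
- Q present, with what was taken out counted in, in percent of the G first charged, after blue
- Q present, with what was taken out counted in, in percent of the G first charged, after grey

- what is taken out of Q is counted as made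
- additions bring no volume worth counting

Join delta's two ends. The late end I take as a plateau near 34.0% of the charge, though that is a reading still creeping up, and the early end is 18.8% already at 3.00 h. Joined by an exponential climb, they give the closing time (an apparent relaxation time), the time in which the gap between Q and its plateau shrinks by a factor e: 3.73 h. The curve overshoots the reading at 8.00 h by 1.3 percentage points and the one at 15.0 h by 1.5 points, so it is good to about that. Delta has run 6.70 closing times by 25 h, so I expect Q near 34.0% there, and waiting should add little on either view below.

Ann says the closing time is X dying. In eta, −ln(1−Q)/t stays at 0.0483 /h and 0.0449 /h up to 30.2%, with no balance in sight, so fresh X should start a new climb.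

Bea says delta sits at a balance, and eta, at 10 °C against 25 °C, need not share it. Taking out 30.6% of the charge lets the remainder return to the same share, which gives 54.2% counted in, while added X gains nothing.

The forecast is Ann's: 33.9% now, 35% after blue, 45.5% after grey, best grey, on the ground that “almost no X is active at 25 h”.

The flask gives 34.1%. Violet adds 15 points, more than grey's 3.8 points, so violet is best; blue ends at 33.8% and grey at 37.8%.

    G + X ⇌ Q + X, rate k1*[G]*[X] forward; the back reaction follows from the equilibrium constant (K = 1.60, k = 0.755 /M/h, Ea = 74.0 kJ/mol, ΔH = −47.0 kJ/mol)
    Q ⇌ E (K = 0.890, k = 1.52 /h, Ea = 100 kJ/mol, ΔH = 1.00 kJ/mol)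
    E + X ⇌ G + X, rate k3*[X]*[E] forward; the back reaction follows from the equilibrium constant (k = 0.469 /M/h, Ea = 78.0 kJ/mol)
    X → J (k = 0.131 /h, Ea = 98.0 kJ/mol)
    (constants at 25 °C)

Ann keeps her region: in delta X is down to 3.78% of its charge at 25.0 h, and the neighbour charged with 24 mol% of X reaches Q 38.3% at 25.0 h, above delta's 34.1%. Bea's move pays in delta, which at 25.0 h holds E 30.3% beside Q 34.1%, and the relaxation half-life of Q and E by their own step alone is 0.215 h, short against 25 h. In delta, after 6.70 closing times, waiting adds 0.42 points. For the neighbour stopped at 6.0 h, the joined curve with the same closing time gives 27.2%, and that flask holds Q 26.5%.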